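(The data are simulated from invented constants.)

- Start from a time constant, that of the reagent. It is the limiting reagent of Sunday's and Monday's flasks, 0.240 M against 0.600 M of substrate together. If each substrate molecule that reacts takes one reagent, conversion is capped at 40.0% of the substrates.

common to all: left-handed substrate 0.30 M; right-handed substrate 0.30 M

| charge | reagent | precatalyst | remark | time |
|---|---|---|---|---|
| ochre | 0.24 M | 1.2 mM | run made earlier |  |
| violet | 0.24 M | 2 mM | run made earlier |  |
| Sunday's | 0.240 M | 3.0 mM |  | 20 h |
| Monday's | 0.240 M | 1.5 mM |  | 20 h |

| run | time / h | right-handed substrate / % | left-handed substrate / % | left-handed product / % |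
|---|---|---|---|---|
| ochre | 1.00 | 48 | 49 | 0 |
| ochre | 2.00 | 47 | 49 | 0 |
| ochre | 4.00 | 45 | 50 | 0 |
| ochre | 8.00 | 40 | 50 | 0 |
| ochre | 15.0 | 34 | 48 | 3 |
| violet | 1.00 | 48 | 51 | 0 |
| violet | 2.00 | 45 | 52 | 0 |
| violet | 4.00 | 42 | 51 | 3 |
| violet | 8.00 | 33 | 51 | 0 |
| violet | 15.0 | 25 | 47 | 2 |

(scatter of a reading: 1.5 percentage points)

- free catalyst is single-handed; left-handed substrate and right-handed substrate are mirror images of each other, charged as a racemate, each of them at the stated concentration
- an excess is the difference of the two amounts in percent of their sum
- an excess is below zero if the other one leads

- which of the two ends with the higher excess of right-handed substrate over left-handed substrate among what is left of the two ("neither" if they lie within 2 percentage points) (Sunday's / Monday's / neither)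
- excess of right-handed substrate over left-handed substrate among what is left of the two at the end, Sunday's
- excess of right-handed substrate over left-handed substrate among what is left of the two at the end, Monday's

- Write the balance with that one-to-one count: the share of reagent left is one minus conversion over that cap. In violet, the right-handed substrate lost plus the left-handed product at 15.0 h leaves a reading of 32.5% of the reagent.
- If [reagent] falls exponentially, violet's readings give 13.3 h as the reagent time constant, the time in which [reagent] falls by a factor e, at 2 mM of precatalyst.
- I take this constant as inversely proportional to the precatalyst. Violet then predicts 22.2 h for ochre, and ochre's own last readings give 23.3 h.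
- Now turn the question round. I take the excess to follow conversion, so on this reckoning "neither" asks for nearly equal reagent left in the two flasks.
- Scaling gives 8.90 h for Sunday's, leaving 10.6% of the reagent at the end. It gives 17.8 h for Monday's, leaving 32.5%, about a third, so the two stand far apart.
- Monday's has the same precatalyst times time as violet at its last reading, so on this reckoning Monday's should end at the excess read there, −30.6%.
- For Sunday's, with violet's split of conversion, I get right-handed substrate 16.9% and left-handed substrate 47.3%, so −47.5%. Monday's leads by more than the margin.
- The forecast says Monday's, with −57% for Sunday's and −27% for Monday's: “Right-handed decay fits first order, with no clear reagent dependence”. On Sunday's it lies lower than my figure.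
- The flasks give Monday's as the higher, with −42.8% for Sunday's and −26.7% for Monday's.

    reagent + free catalyst → spent catalyst (k = 2.70 L mol⁻¹ h⁻¹)
    free catalyst + left-handed substrate ⇌ catalyst intermediate A (K = 1.50 L mol⁻¹, k = 2000 L mol⁻¹ h⁻¹)
    precatalyst → free catalyst (k = 1.20 h⁻¹)
    reagent + catalyst intermediate A → free catalyst + left-handed product (k = 110 L mol⁻¹ h⁻¹)
    reagent + catalyst intermediate B → free catalyst + right-handed product (k = 42.0 L mol⁻¹ h⁻¹)
    free catalyst + right-handed substrate ⇌ catalyst intermediate B (K = 68.0 L mol⁻¹, k = 4700 L mol⁻¹ h⁻¹)

- Sunday's ends with 15% of its charged reagent, so its reagent time constant comes to 10.6 h, longer than reckoned. A neighbour of Monday's with 3.70 mM of precatalyst scales to 7.21 h, which leaves 6.25% of the reagent. That flask ends with 9.5% of its reagent and an excess of −47.1%.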